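The earlier runs and the new flask are calculated from invented constants.

Two conversions and one direction are asked of the flasks winter and summer, and one quantity answers them: the spending ratio.

| setting | gamma | zeta | winter | summer |
|---|---|---|---|---|
| electrophile | 0.080 M (fed, over 3.0 min) | 0.026 M (fed, over 3.0 min) | 0.053 M (fed, over 3.0 min) | 0.053 M (fed, over 3.0 min) |
| nucleophile | 0.0477 M | 0.0477 M | 0.0480 M | 0.0720 M |
| remark | run made earlier; the fed solution adds 0.10 times the starting volume | run made earlier; the fed solution adds 0.10 times the starting volume | the fed solution adds 0.10 times the starting volume | the fed solution adds 0.10 times the starting volume |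
| time |  |  | 1.5 h | 1.5 h |

| run | time / min | electrophile / % | target / % |
|---|---|---|---|
| gamma | 4.00 | 93 | 7 |
| gamma | 6.00 | 86 | 13 |
| gamma | 10.0 | 81 | 21 |
| gamma | 15.0 | 76 | 26 |
| gamma | 25.0 | 71 | 19 |
| gamma | 40.0 | 70 | 16 |
| gamma | 50.0 | 70 | 16 |
| zeta | 4.00 | 89 | 11 |
| zeta | 6.00 | 83 | 19 |
| zeta | 10.0 | 73 | 25 |
| zeta | 15.0 | 65 | 33 |
| zeta | 25.0 | 46 | 35 |
| zeta | 40.0 | 35 | 37 |
| zeta | 50.0 | 31 | 35 |

(standard deviation of a reading: 2 percentage points)

- charges are per starting volume, the dose included; the dosed solution carries all of it
- the numbers in the tables scatter by 2 percentage points (one standard deviation)

1. part of the electrophile that has reacted at the end, winter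
2. part of the electrophile that has reacted at the end, summer
3. what raising the concentration of nucleophile from its lowest to its highest value here does to the part of the electrophile that has reacted (changes below 5 percentage points count as none) (it falls / it rises / no change)

The first way to this ratio uses the end of the gamma flask. Its electrophile holds at 70% from 40.0 min to 50.0 min, which is read as its nucleophile being used up:

nucleophile charged / electrophile consumed = 1.99

This is the spending ratio, the nucleophile consumed per electrophile consumed.

The second way uses rates, not an end point. The zeta flask keeps moving, and if its rate is first order in each partner, its first-order loss of electrophile falls with its nucleophile: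

early rate = 0.0330 /min, late rate = 0.0158 /min

Electrophile consumed at the middle of each span = 0.00494 M and 0.0160 M

ratio that fits this fall = 1.83

The two ways nearly agree, and the rate way is the looser one, since one scatter on the last zeta reading moves the late rate by 16.3%. The end-point figure is therefore carried. It gives each flask an estimated stall, the conversion near which it levels off at this ratio, with nucleophile as the limiting reagent; this is an estimate, not a bound:

stall = nucleophile / (ratio × electrophile): winter 45.6%, summer 68.4%

The shortfall from this stall at the asked time is reckoned as a small correction. The early zeta rate gives a rate constant of 0.872 /M/min. Near the stall, free nucleophile is taken to decay pseudo-first-order against the electrophile left over: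

decay rate = ratio × constant × electrophile left: winter 0.0500 /min, summer 0.0291 /min

shortfall = stall × (1 − stall) × exp(−decay rate × time): winter 0.28 percentage points, summer 1.6 points

This reckoning commits to 45.3% for winter and 66.8% for summer, a rise of 21 points against the 5 points that counts.

The forecast, built on “two nucleophile per electrophile”, stands at 45% for winter and 66% for summer, with it rises.

The flask gives 45.6% for winter and 66.5% for summer; with more nucleophile it rises, by 21 points.

    electrophile + nucleophile ⇌ acid set free + target (K = 0.450, k = 1.07 /M/min)
    nucleophile + acid set free ⇌ protonated nucleophile, settled at all times (K = 17000 /M)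
    target → over-reaction product (k = 0.0198 /min)

The difference in nucleophile is the reason for that rise: the summer flask charged with winter's nucleophile ends at 45.6% instead of 66.5%. At 1.50 h the summer flask keeps 3.3% of its nucleophile free against 33% of its electrophile, with 0.0312 M standing as protonated nucleophile. A further flask like summer, with 0.13 M of electrophile, has an estimated stall of 27.9% by the ratio of 1.99, and it ends at 28.6%.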